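(The runs are calculated with made-up constants, and the scatter is random.)

Count turnovers. The flasks share one enzyme charge, and the question is how much free target stands in each at the end.

| setting | oak | larch | Saturday's | Friday's | Sunday's | Tuesday's |
|---|---|---|---|---|---|---|
| starting material | 35 mM | 190 mM | 40 mM | 80 mM | 150 mM | 300 mM |
| enzyme | 6.2 µM | 6.2 µM | 6.2 µM | 6.2 µM | 6.2 µM | 6.2 µM |
| remark | run made earlier | run made earlier |  |  |  |  |
| time |  |  | 3.0 h | 3.0 h | 3.0 h | 3.0 h |

| oak: time / h | oak: target / % | larch: time / h | larch: target / % |
|---|---|---|---|
| 0.500 | 21 | 0.250 | 1 |
| 1.00 | 19 | 0.417 | 1 |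
| 1.50 | 7 | 0.667 | 0 |
| 2.00 | 2 | 1.00 | 2 |
| 2.50 | 3 | 2.00 | 3 |
| 3.00 | 1 | 3.00 | 1 |

(standard deviation of a reading: 1.5 percentage points)

- [target] (only what is free in solution) at the end for Saturday's, Friday's, Sunday's, Tuesday's, in this order
- the course of these numbers from the first flask to the last (hardly changes / falls, then rises / rises, then falls / falls all the way / rises all the way)

- a reading or a percentage of target counts all its forms, free or not
- the concentration of target that is asked is that of its free form alone
- "hardly changes" means that all values lie within two and a half points (for a concentration: within two and a half percent of the largest)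

In the oak run, target rises and is consumed again: it reads 21% at 0.500 h and 2% at 2.00 h. If the enzyme both makes and consumes target, each molecule of starting material costs two turnovers, so the oak charge cost 70.0 mM, taken as spent by 2.00 h. Scaled to 3.0 h, that gives 105 mM: the turnover budget, the concentration of turnovers that 6.2 µM enzyme delivers in the flask time at the oak pace.

Two chemists dispute what this number is worth. The first, whose reckoning is my own, holds the pace constant at every charge. Saturday's flask needs 80.0 mM, less than the budget, so it should end cleared. Tuesday's flask needs 600 mM, more than the budget, so it should end unfinished with its full budget spent.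

The second chemist starts from the larch run. Its reading of 3% at 2.00 h, on a charge of 190 mM, is about 5.70 mM, against a reading of 7.35 mM at 0.500 h in the oak run, on a charge of 35 mM. The conclusion drawn is that “high starting material probably throttles formation”, that is, substrate inhibition. The forecast is this side's: 0.5 mM, 10 mM, 3.5 mM and 2.5 mM, with the course rises, then falls.

The simulation gives 0.0696 mM, 3.41 mM, 4.76 mM and 2.04 mM, with the course rises, then falls; Friday's flask ends well under the forecast.

    crystals ⇌ target, rate k1*(cs1 - [target]) while solid is left; crystals form when [target] > cs1 (solubility = 15.0 mM, k = 0.00680 s⁻¹)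
    enzyme + target → enzyme + over-reaction product (k = 170 L mol⁻¹ s⁻¹)
    starting material + enzyme → target + enzyme, rate k3*[starting material]*[enzyme]/(1 + ([starting material]/Km3) + ([starting material]/Ksi3)^2) (0.0600 M, 27.0 mM, k = 140 L mol⁻¹ s⁻¹)

Tuesday's flask still holds 92.5% of its starting material at the end. Counting one turnover per starting material consumed and one per over-reaction product formed, Tuesday's flask spent 43.0 mM, less than the budget of 105 mM, so Tuesday's flask fell short of the constant pace and the first chemist loses there. The constant pace keeps Saturday's flask, which spent 79.9 mM, within the budget, and ended with over-reaction product at 99.8%.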